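**Retrosynthetic overview**

1. The target is a 3,4-dihydro-2H-pyran whose C2 is the spiro α-carbon (C11, eudesmane numbering) of the cis-fused γ-lactone of an alantolactone unit and whose C5 carries a 4-ethenyl-4-methyl-3-isopropenylcyclohexyl (elemane-type) group.
2. Enabling feature: in the pyran ring, O1–C6=C5–C4 is a masked 2-substituted acrolein (1-oxadiene), C2–C3 is the former exocyclic C11=C13 of an α-methylene-γ-butyrolactone, and C4 is an isolated CH2 next to an aldehyde α-carbon (C5), i.e. a formaldehyde carbon.
3. Key disconnection: three-component domino α-methylenation/hetero-Diels–Alder of aldehyde 13, formaldehyde and (+)-alantolactone 14, forming C4–C5, C3–C4 and O1–C2 and setting the spiro centre; the pyran ring is formed last.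
4. Aldehyde 13: cyclohexane ring by catalytic asymmetric Diels–Alder reaction of diene 2 with enal ester 3, a temporary trans-fused γ-lactone to steer a face-selective hydrogenation, then lactone opening and double Wittig methylenation.
5. Ring order: cyclohexane (step 2), temporary lactone (step 3, opened in step 5), dihydropyran (step 10); the decalin and γ-lactone rings arrive intact in 14.

Key step: step 10

Remark: (+)-alantolactone 14 is taken as a commercial natural product; the cyclohexyl half of the target as written is antipodal to natural (−)-β-elemene at all three centres, so it is built de novo by asymmetric catalysis.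

Remark: the facial sense of the catalyst in step 2 is assigned from the usual model for α-substituted enals bound to prolinol-derived oxazaborolidinium ions; the mirror-image catalyst is used if that model does not hold for 3.

TBS = tert-butyldimethylsilyl. Locants O1–C6 refer to the new pyran ring; C11, C13, H-7 and H-8 refer to eudesmane numbering of 14.

**Route**

Step 1
Reactants: 1 tert-butyl(but-3-yn-1-yloxy)dimethylsilane
Product: 2 tert-butyldimethyl[(3-methylidenepent-4-en-1-yl)oxy]silane
Conditions: ethylene (1 atm), second-generation Grubbs catalyst RuCl2(=CHPh)(PCy3)(H2IMes) (3 mol %), PhMe, 80 °C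
Reagents that add atoms: ethylene, C=C
Why: Ethylene–alkyne cross enyne metathesis is a standard conversion of a terminal alkyne into a 2-substituted buta-1,3-diene, and no stereocentre is formed.

Step 2
Reactants: 2 tert-butyldimethyl[(3-methylidenepent-4-en-1-yl)oxy]silane; 3 ethyl (2E)-3-methyl-4-oxobut-2-enoate
Product: 4 ethyl (1S,6S)-3-{2-[(tert-butyldimethylsilyl)oxy]ethyl}-6-formyl-6-methylcyclohex-3-ene-1-carboxylate
Conditions: (R)-3,3-diphenyl-1-(o-tolyl)tetrahydro-1H,3H-pyrrolo[1,2-c][1,3,2]oxazaborole (20 mol %) activated with Tf2NH (18 mol %), CH2Cl2, −78 to −40 °C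
Reagents that add atoms: none
Why: Catalytic enantioselective Diels–Alder reaction under cationic oxazaborolidine catalysis, in which the catalyst-bound aldehyde directs the "para" orientation (diene CH2 next to the substituted carbon bonds to the ester-bearing β-carbon), the E geometry of 3 fixes CHO trans to CO2Et at the new quaternary C6 and tertiary C1, and the catalyst's face shielding should set their absolute configuration.

Step 3
Reactants: 4 ethyl (1S,6S)-3-{2-[(tert-butyldimethylsilyl)oxy]ethyl}-6-formyl-6-methylcyclohex-3-ene-1-carboxylate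
Product: 6 (3aS,7aS)-6-{2-[(tert-butyldimethylsilyl)oxy]ethyl}-3a-methyl-3a,4,7,7a-tetrahydro-2-benzofuran-1(3H)-one (trans-fused), via hydroxy ester 5 (not isolated)
Conditions: NaBH4, EtOH, 0 °C; then PPTS (10 mol %), PhMe, 80 °C
Reagents that add atoms: none
Why: Chemoselective borohydride reduction of the aldehyde beside the ester, then acid-catalysed lactonisation (intramolecular transesterification) to the trans-fused γ-lactone, with no change at the stereocentres.

Step 4
Reactants: 6 (3aS,7aS)-6-{2-[(tert-butyldimethylsilyl)oxy]ethyl}-3a-methyl-3a,4,7,7a-tetrahydro-2-benzofuran-1(3H)-one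
Product: 7 (3aS,6S,7aS)-6-{2-[(tert-butyldimethylsilyl)oxy]ethyl}-3a-methylhexahydro-2-benzofuran-1(3H)-one
Conditions: H2 (1 atm), PtO2 (5 mol %), EtOAc, rt
Reagents that add atoms: none
Why: Heterogeneous catalytic hydrogenation of the trisubstituted alkene, in which the trans ring fusion locks the angular methyl group axial over one face of the double bond, so hydrogen should add to the opposite face (that of H-7a) and place the C6 side chain equatorial and cis to the methyl group.

Step 5
Reactants: 7 (3aS,6S,7aS)-6-{2-[(tert-butyldimethylsilyl)oxy]ethyl}-3a-methylhexahydro-2-benzofuran-1(3H)-one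
Product: 8 1-[(1S,2S,5S)-5-{2-[(tert-butyldimethylsilyl)oxy]ethyl}-2-(hydroxymethyl)-2-methylcyclohexyl]ethan-1-one
Conditions: MeLi (1.1 equiv), THF, −78 °C; aq. NH4Cl
Reagents that add atoms: methyllithium, [Li]C
Why: Mono-addition of an organolithium to a γ-lactone should stop at the lithium hemiketal at low temperature and release the methyl ketone on work-up, leaving the stereocentres untouched.

Step 6
Reactants: 8 1-[(1S,2S,5S)-5-{2-[(tert-butyldimethylsilyl)oxy]ethyl}-2-(hydroxymethyl)-2-methylcyclohexyl]ethan-1-one
Product: 9 (1S,2S,4S)-2-acetyl-4-{2-[(tert-butyldimethylsilyl)oxy]ethyl}-1-methylcyclohexane-1-carbaldehyde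
Conditions: Dess–Martin periodinane, NaHCO3, CH2Cl2, 0 °C to rt
Reagents that add atoms: none
Why: Dess–Martin oxidation of the neopentyl primary alcohol under buffered, non-epimerising conditions, where only the open hydroxy ketone tautomer has an oxidisable C–H, so a cyclic hemiketal form cannot be over-oxidised.

Step 7
Reactants: 9 (1S,2S,4S)-2-acetyl-4-{2-[(tert-butyldimethylsilyl)oxy]ethyl}-1-methylcyclohexane-1-carbaldehyde
Product: 11 tert-butyl{2-[(1S,3R,4R)-4-ethenyl-4-methyl-3-(prop-1-en-2-yl)cyclohexyl]ethoxy}dimethylsilane, via vinyl ketone 10 (not isolated)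
Conditions: Ph3PCH3Br (5 equiv), KOtBu (4.8 equiv), THF, 0 °C, then 60 °C
Reagents that add atoms: methylidenetriphenylphosphorane (made in the flask), C=P(c1ccccc1)(c1ccccc1)c1ccccc1
Why: Double Wittig methylenation turns the formyl group into the vinyl group and the acetyl group into the isopropenyl group, with the non-enolisable aldehyde reacting first and the hindered ring C–H next to the ketone not expected to be deprotonated, so the stereocentres are kept.

Step 8
Reactants: 11 tert-butyl{2-[(1S,3R,4R)-4-ethenyl-4-methyl-3-(prop-1-en-2-yl)cyclohexyl]ethoxy}dimethylsilane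
Product: 12 2-[(1S,3R,4R)-4-ethenyl-4-methyl-3-(prop-1-en-2-yl)cyclohexyl]ethan-1-ol
Conditions: Bu4NF, THF, rt
Reagents that add atoms: none
Why: Fluoride-mediated cleavage of a primary silyl ether, a routine deprotection that does not touch the alkenes or stereocentres.

Step 9
Reactants: 12 2-[(1S,3R,4R)-4-ethenyl-4-methyl-3-(prop-1-en-2-yl)cyclohexyl]ethan-1-ol
Product: 13 2-[(1S,3R,4R)-4-ethenyl-4-methyl-3-(prop-1-en-2-yl)cyclohexyl]acetaldehyde
Conditions: Dess–Martin periodinane, NaHCO3, CH2Cl2, 0 °C to rt
Reagents that add atoms: none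
Why: Dess–Martin oxidation of a primary alcohol to the aldehyde under neutral conditions that tolerate the three alkenes; the ring stereocentre is β to the carbonyl and cannot epimerise.

Step 10
Reactants: 13 2-[(1S,3R,4R)-4-ethenyl-4-methyl-3-(prop-1-en-2-yl)cyclohexyl]acetaldehyde; 14 (+)-alantolactone (3.0 equiv)
Product: 16 target spiro dihydropyran (pyran C2 = lactone C11 in the 11R configuration; O1 on the α-face cis to H-7; pyran C5 bears the (1S,3R,4R)-cyclohexyl group), via enal 15 (not isolated)
Conditions: paraformaldehyde (1.5 equiv), i-Pr2NH2+ CF3CO2− (30 mol %), BHT (5 mol %), PhMe (1 M), sealed tube, 70 °C, then 125 °C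
Reagents that add atoms: formaldehyde (as paraformaldehyde), C=O
Why: The hindered secondary ammonium salt condenses with formaldehyde to an iminium ion that is attacked by the enol of 13 (Mannich reaction), and β-elimination of the amine gives the 2-substituted acrolein 15 with loss of water, which creates the C4–C5 bond of the future pyran; 15 then reacts in its s-cis form as a 1-oxadiene (O1=C6–C5=C4) with the exocyclic C11=C13 of 14 in a thermal hetero-Diels–Alder reaction that forms C3–C4 and O1–C2. The closest known reaction types are the amine-salt-mediated α-methylenation of aldehydes, the domino condensation/hetero-Diels–Alder sequence of 1-oxadienes formed in situ, and the thermal cycloaddition of acrolein or methacrolein to acrylates and methacrylates, which gives 2-alkoxycarbonyl-3,4-dihydro-2H-pyrans with the same orientation. The dihydropyran ring is closed by a concerted but asynchronous [4+2] cycloaddition in which C3–C4 bonding runs ahead, so that both developing termini sit α to a carbonyl group and O1 ends on the carbonyl-bearing C2, giving the spiro fusion. The only new stereocentre, spiro C2, is controlled by 14: the heterodiene should approach the convex α-face of the cis-fused γ-lactone (the face of H-7 and H-8), which places O1 cis to H-7 as required, while C5 is sp2 and the cyclohexyl centres of 13 are untouched. The step needs cross- over self-cycloaddition of 15 and reaction at C11=C13 rather than at the vinyl, isopropenyl and ring-B alkenes; this should be secured by the excess of 14, by the low stationary concentration of 15 that in situ methylenation provides, by the carbonyl activation and exposed s-cis-locked geometry of the methylene lactone, and by an amine too hindered to add to 14 in an aza-Michael reaction.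

**Compound list**

1 | tert-butyl(but-3-yn-1-yloxy)dimethylsilane | C#CCCO[Si](C)(C)C(C)(C)C | starting material
2 | tert-butyldimethyl[(3-methylidenepent-4-en-1-yl)oxy]silane | C=CC(=C)CCO[Si](C)(C)C(C)(C)C | intermediate
3 | ethyl (2E)-3-methyl-4-oxobut-2-enoate | CCOC(=O)/C=C(\C)C=O | starting material
4 | ethyl (1S,6S)-3-{2-[(tert-butyldimethylsilyl)oxy]ethyl}-6-formyl-6-methylcyclohex-3-ene-1-carboxylate | O=C[C@@]1(C)CC=C(CCO[Si](C)(C)C(C)(C)C)C[C@@H]1C(=O)OCC | intermediate
5 | ethyl (1S,6S)-3-{2-[(tert-butyldimethylsilyl)oxy]ethyl}-6-(hydroxymethyl)-6-methylcyclohex-3-ene-1-carboxylate | OC[C@@]1(C)CC=C(CCO[Si](C)(C)C(C)(C)C)C[C@@H]1C(=O)OCC | intermediate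
6 | (3aS,7aS)-6-{2-[(tert-butyldimethylsilyl)oxy]ethyl}-3a-methyl-3a,4,7,7a-tetrahydro-2-benzofuran-1(3H)-one | O1C[C@@]2(C)CC=C(CCO[Si](C)(C)C(C)(C)C)C[C@@H]2C1=O | intermediate
7 | (3aS,6S,7aS)-6-{2-[(tert-butyldimethylsilyl)oxy]ethyl}-3a-methylhexahydro-2-benzofuran-1(3H)-one | O1C[C@@]2(C)CC[C@H](CCO[Si](C)(C)C(C)(C)C)C[C@@H]2C1=O | intermediate
8 | 1-[(1S,2S,5S)-5-{2-[(tert-butyldimethylsilyl)oxy]ethyl}-2-(hydroxymethyl)-2-methylcyclohexyl]ethan-1-one | OC[C@@]1(C)CC[C@H](CCO[Si](C)(C)C(C)(C)C)C[C@@H]1C(C)=O | intermediate
9 | (1S,2S,4S)-2-acetyl-4-{2-[(tert-butyldimethylsilyl)oxy]ethyl}-1-methylcyclohexane-1-carbaldehyde | O=C[C@@]1(C)CC[C@H](CCO[Si](C)(C)C(C)(C)C)C[C@@H]1C(C)=O | intermediate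
10 | 1-[(1S,2R,5S)-5-{2-[(tert-butyldimethylsilyl)oxy]ethyl}-2-ethenyl-2-methylcyclohexyl]ethan-1-one | C=C[C@@]1(C)CC[C@H](CCO[Si](C)(C)C(C)(C)C)C[C@@H]1C(C)=O | intermediate
11 | tert-butyl{2-[(1S,3R,4R)-4-ethenyl-4-methyl-3-(prop-1-en-2-yl)cyclohexyl]ethoxy}dimethylsilane | C=C[C@@]1(C)CC[C@H](CCO[Si](C)(C)C(C)(C)C)C[C@@H]1C(=C)C | intermediate
12 | 2-[(1S,3R,4R)-4-ethenyl-4-methyl-3-(prop-1-en-2-yl)cyclohexyl]ethan-1-ol | C=C[C@@]1(C)CC[C@H](CCO)C[C@@H]1C(=C)C | intermediate
13 | 2-[(1S,3R,4R)-4-ethenyl-4-methyl-3-(prop-1-en-2-yl)cyclohexyl]acetaldehyde | C=C[C@@]1(C)CC[C@H](CC=O)C[C@@H]1C(=C)C | intermediate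
14 | (+)-alantolactone, (3aR,5S,8aR,9aR)-5,8a-dimethyl-3-methylidene-3a,5,6,7,8,8a,9,9a-octahydronaphtho[2,3-b]furan-2(3H)-one | C=C1C(=O)O[C@@H]2C[C@@]3(C)CCC[C@H](C)C3=C[C@H]12 | starting material
15 | 2-[(1S,3R,4R)-4-ethenyl-4-methyl-3-(prop-1-en-2-yl)cyclohexyl]prop-2-enal | C=C[C@@]1(C)CC[C@H](C(=C)C=O)C[C@@H]1C(=C)C | intermediate
16 | target: spiro[3,4-dihydro-2H-pyran-2,11'-eudesmanolide] with the (1S,3R,4R)-4-ethenyl-4-methyl-3-(prop-1-en-2-yl)cyclohexyl group on pyran C5; eudesmane centres 4S,7S,8R,10R,11R, pyran O on the α-face of C11 | C=C[C@@]1(C)CC[C@H](C2=CO[C@@]3(CC2)C(=O)O[C@@H]2C[C@@]4(C)CCC[C@H](C)C4=C[C@@H]23)C[C@@H]1C(=C)C | target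

**Summary**

Total step count: 10. Longest linear sequence: 10 steps (1 to 16; 3 and 14 enter as commercial compounds).

**Steps most likely to fail**

Step 10. What may go wrong: the cross cycloaddition may be outrun by self-cycloaddition or oligomerisation of the transient enal; the methylenation may stall at the Mannich-base stage; or the enol ether may be hydrated by the water and ammonium salt present at high temperature. Fallback: setting out from 13, the aldehyde is condensed with dimethylmethyleneiminium iodide (CH2=NMe2+ I−, Et3N, CH2Cl2) to the Mannich base 3-(dimethylamino)-2-[(1S,3R,4R)-4-ethenyl-4-methyl-3-(prop-1-en-2-yl)cyclohexyl]propanal F1. F1 should lose dimethylamine on warming with acetic acid or on silica gel to give enal 15 as an isolated compound. 15 and 14 are then combined, free of amine and water, in CH2Cl2 with BHT under about 12 kbar hydrostatic pressure. This discrete, pressure-driven hetero-Diels–Alder reaction comes back to the route at 16.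

Step 2. What may go wrong: slow turnover with a trisubstituted, doubly activated dienophile and a 2-alkyl diene; erosion of regio- or facial selectivity by competing activation through the ester; or acid-induced loss of the silyl ether and polymerisation of the diene. Fallback: setting out from 2 and 3, an achiral Lewis acid (Me2AlCl, CH2Cl2, −78 °C) should give the same adduct as a racemate, that is 4 together with its mirror image ethyl (1R,6R)-3-{2-[(tert-butyldimethylsilyl)oxy]ethyl}-6-formyl-6-methylcyclohex-3-ene-1-carboxylate F2. Reduction and lactonisation as in step 3 then give 6 together with (3aR,7aR)-6-{2-[(tert-butyldimethylsilyl)oxy]ethyl}-3a-methyl-3a,4,7,7a-tetrahydro-2-benzofuran-1(3H)-one F4, by way of 5 and ethyl (1R,6R)-3-{2-[(tert-butyldimethylsilyl)oxy]ethyl}-6-(hydroxymethyl)-6-methylcyclohex-3-ene-1-carboxylate F3. The racemic lactone is opened with (S)-1-phenylethylamine and AlMe3 to two diastereomeric hydroxy amides: (1S,6S)-3-{2-[(tert-butyldimethylsilyl)oxy]ethyl}-6-(hydroxymethyl)-6-methyl-N-[(1S)-1-phenylethyl]cyclohex-3-ene-1-carboxamide F5 (from 6) and its (1R,6R) diastereomer F6 (from F4). These are separated by crystallisation or chromatography. Heating F5 with camphorsulfonic acid in toluene should re-close the lactone with loss of the amine, and the classical resolution comes back to the route at 6.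

Step 4. What may go wrong: insufficient facial discrimination on the catalyst surface, or migration of the double bond before reduction, giving the C6 epimer. Fallback: setting out from hydroxy ester 5, which is isolated after the borohydride reduction instead of being lactonised, a hydroxyl-directed homogeneous hydrogenation with [Ir(cod)(PCy3)(py)]PF6 (H2, CH2Cl2) should deliver hydrogen to the ring face that carries the CH2OH group. This should give ethyl (1S,2S,5S)-5-{2-[(tert-butyldimethylsilyl)oxy]ethyl}-2-(hydroxymethyl)-2-methylcyclohexane-1-carboxylate F7. PPTS in toluene then closes the lactone and comes back to the route at 7.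

**Further compounds**

F1 | step 10 | 3-(dimethylamino)-2-[(1S,3R,4R)-4-ethenyl-4-methyl-3-(prop-1-en-2-yl)cyclohexyl]propanal (mixture at C2) | C=C[C@@]1(C)CC[C@H](C(CN(C)C)C=O)C[C@@H]1C(=C)C
F2 | step 2 | ethyl (1R,6R)-3-{2-[(tert-butyldimethylsilyl)oxy]ethyl}-6-formyl-6-methylcyclohex-3-ene-1-carboxylate | O=C[C@]1(C)CC=C(CCO[Si](C)(C)C(C)(C)C)C[C@H]1C(=O)OCC
F3 | step 2 | ethyl (1R,6R)-3-{2-[(tert-butyldimethylsilyl)oxy]ethyl}-6-(hydroxymethyl)-6-methylcyclohex-3-ene-1-carboxylate | OC[C@]1(C)CC=C(CCO[Si](C)(C)C(C)(C)C)C[C@H]1C(=O)OCC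
F4 | step 2 | (3aR,7aR)-6-{2-[(tert-butyldimethylsilyl)oxy]ethyl}-3a-methyl-3a,4,7,7a-tetrahydro-2-benzofuran-1(3H)-one | O1C[C@]2(C)CC=C(CCO[Si](C)(C)C(C)(C)C)C[C@H]2C1=O
F5 | step 2 | (1S,6S)-3-{2-[(tert-butyldimethylsilyl)oxy]ethyl}-6-(hydroxymethyl)-6-methyl-N-[(1S)-1-phenylethyl]cyclohex-3-ene-1-carboxamide | OC[C@@]1(C)CC=C(CCO[Si](C)(C)C(C)(C)C)C[C@@H]1C(=O)N[C@@H](C)c1ccccc1
F6 | step 2 | (1R,6R)-3-{2-[(tert-butyldimethylsilyl)oxy]ethyl}-6-(hydroxymethyl)-6-methyl-N-[(1S)-1-phenylethyl]cyclohex-3-ene-1-carboxamide | OC[C@]1(C)CC=C(CCO[Si](C)(C)C(C)(C)C)C[C@H]1C(=O)N[C@@H](C)c1ccccc1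
F7 | step 4 | ethyl (1S,2S,5S)-5-{2-[(tert-butyldimethylsilyl)oxy]ethyl}-2-(hydroxymethyl)-2-methylcyclohexane-1-carboxylate | OC[C@@]1(C)CC[C@H](CCO[Si](C)(C)C(C)(C)C)C[C@@H]1C(=O)OCC
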